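**Retrosynthetic overview**

1. C8–prenyl bond: taken back to the 5-O-prenyl ether of the flavanonol (para-Claisen–Cope transfer, O5 to C6 to C8). The ether is both the 5-OH protecting group and the prenyl source, so 8- versus 6-prenyl isomers never have to be separated.
2. Ring C and both stereocentres: the C2–C3 and O1–C2 bonds are cut together, back to a ring-A α-chloro ketone and a ring-B aldehyde (asymmetric Darzens condensation, then fluoride unmasking and 6-endo oxirane opening in the same flask).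
3. α-Chloro ketone: from the mono-prenyl ether of the symmetric 2,6-dihydroxy-4-methoxyacetophenone (silylation, then chlorination of its silyl enol ether); the ether comes from the acetophenone and prenyl bromide.
4. Ring order: rings A and B are bought; the oxirane forms first and the pyranone ring C second, both in the one-flask key step; no ring is formed afterwards.

Assumption: all three starting materials are bought as catalogue chemicals, and the sense of induction of the ammonium catalyst (inferred from the cinchonidinium/cinchoninium pseudo-enantiomer pair) is confirmed on the first run.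

**Route**

Step 1
Reactants: 1 1-(2,6-dihydroxy-4-methoxyphenyl)ethanone; 2 1-bromo-3-methylbut-2-ene (prenyl bromide)
Product: 3 1-[2-hydroxy-4-methoxy-6-(3-methylbut-2-enyloxy)phenyl]ethanone
Conditions: K2CO3 (1.5 equiv), 2 (1.05 equiv), acetone, reflux
Reagents that add atoms: none
Why: Williamson ether synthesis on a symmetric diol, where after the first O-alkylation the remaining OH is the only one chelated to the ketone and is much less nucleophilic, so the mono-ether is obtained; no stereocentre.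

Step 2
Reactants: 3 1-[2-hydroxy-4-methoxy-6-(3-methylbut-2-enyloxy)phenyl]ethanone
Product: 5 2-chloro-1-[4-methoxy-2-(3-methylbut-2-enyloxy)-6-(triisopropylsilyloxy)phenyl]ethanone, via silyl enol ether 4 (not isolated)
Conditions: iPr3SiOTf (1.1 equiv), Et3N, CH2Cl2, −78 to 0 °C; then Me3SiOTf (1.2 equiv), Et3N, 0 °C; NaHCO3 wash, solvent swap; then NCS (1.05 equiv), THF, 0 °C
Reagents that add atoms: triisopropylsilyl trifluoromethanesulfonate, CC(C)[Si](C(C)C)(C(C)C)OS(=O)(=O)C(F)(F)F; N-chlorosuccinimide, O=C1CCC(=O)N1Cl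
Why: O-silylation of the phenol, soft enolisation (silyl triflate/amine) to the trimethylsilyl enol ether and its electrophilic α-chlorination, which at 0 °C is much faster than attack on the prenyl alkene or the arene; the bulky silyl ether blocks the phenol that would otherwise displace chloride to a benzofuranone; no stereocentre.

Step 3
Reactants: 5 2-chloro-1-[4-methoxy-2-(3-methylbut-2-enyloxy)-6-(triisopropylsilyloxy)phenyl]ethanone; 6 4-(tert-butyldimethylsilyloxy)benzaldehyde
Product: 9 (2R,3R)-3-hydroxy-2-(4-hydroxyphenyl)-7-methoxy-5-(3-methylbut-2-enyloxy)-2,3-dihydro-4H-chromen-4-one, via silylated epoxy ketone 7 (not isolated), via free-phenol epoxy ketone 8 (not isolated)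
Conditions: N-(4-trifluoromethylbenzyl)cinchonidinium bromide (10 mol %), LiOH·H2O (2 equiv), toluene/CH2Cl2, −10 °C; then, same flask, AcOH (4 equiv), Bu4NF (2.5 equiv), THF, 0 °C to rt
Reagents that add atoms: none
Why: Proposed new method: the chiral ammonium enolate of 5 adds to 6 and the chlorohydrin alkoxide closes to the trans-(2R,3S)-oxirane 7 (asymmetric phase-transfer Darzens condensation; this fixes C3 as R and makes the first ring); buffered fluoride then frees both phenols and the chelated 2'-OH of 8 opens the very labile para-oxybenzylic oxirane carbon in a 6-endo fashion, with inversion or via the para-quinone methide under thermodynamic control, both giving the 2,3-trans (2R,3R) pyranone ring C; the closest known reactions are cinchona-ammonium-catalysed Darzens reactions of α-chloro aryl ketones with aldehydes and the acid-mediated cyclisation of 2'-hydroxychalcone epoxides to trans-dihydroflavonols.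

Step 4
Reactants: 9 (2R,3R)-3-hydroxy-2-(4-hydroxyphenyl)-7-methoxy-5-(3-methylbut-2-enyloxy)-2,3-dihydro-4H-chromen-4-one
Product: 12 (2R,3R)-3,5-dihydroxy-2-(4-hydroxyphenyl)-7-methoxy-8-(3-methylbut-2-enyl)-2,3-dihydro-4H-chromen-4-one, via ortho-dienone 10 (not isolated), via para-dienone 11 (not isolated)
Conditions: Eu(fod)3 [tris(6,6,7,7,8,8,8-heptafluoro-2,2-dimethyloctane-3,5-dionato)europium] (10 mol %), NaHCO3 (1 equiv), chlorobenzene, 85 °C
Reagents that add atoms: none
Why: Aromatic Claisen rearrangement to C6 followed by Cope rearrangement to the para carbon C8 (para-Claisen–Cope sequence, accelerated by chelation of europium between the C4 carbonyl and O5) and enolisation to the 5-OH phenol, as known for 5-O-prenyl flavonoids; C2 and C3 are not touched and the trans-diequatorial arrangement is the stable one.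

**Compound list**

1 | 1-(2,6-dihydroxy-4-methoxyphenyl)ethanone | CC(=O)c1c(O)cc(OC)cc1O | starting material
2 | 1-bromo-3-methylbut-2-ene (prenyl bromide) | CC(C)=CCBr | starting material
3 | 1-[2-hydroxy-4-methoxy-6-(3-methylbut-2-enyloxy)phenyl]ethanone | CC(=O)c1c(O)cc(OC)cc1OCC=C(C)C | intermediate
4 | trimethyl({1-[4-methoxy-2-(3-methylbut-2-enyloxy)-6-(triisopropylsilyloxy)phenyl]ethenyl}oxy)silane | C=C(O[Si](C)(C)C)c1c(O[Si](C(C)C)(C(C)C)C(C)C)cc(OC)cc1OCC=C(C)C | intermediate
5 | 2-chloro-1-[4-methoxy-2-(3-methylbut-2-enyloxy)-6-(triisopropylsilyloxy)phenyl]ethanone | ClCC(=O)c1c(O[Si](C(C)C)(C(C)C)C(C)C)cc(OC)cc1OCC=C(C)C | intermediate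
6 | 4-(tert-butyldimethylsilyloxy)benzaldehyde | O=Cc1ccc(O[Si](C)(C)C(C)(C)C)cc1 | starting material
7 | [(2R,3S)-3-[4-(tert-butyldimethylsilyloxy)phenyl]oxiran-2-yl][4-methoxy-2-(3-methylbut-2-enyloxy)-6-(triisopropylsilyloxy)phenyl]methanone | O=C(c1c(O[Si](C(C)C)(C(C)C)C(C)C)cc(OC)cc1OCC=C(C)C)[C@@H]1O[C@H]1c1ccc(O[Si](C)(C)C(C)(C)C)cc1 | intermediate
8 | [(2R,3S)-3-(4-hydroxyphenyl)oxiran-2-yl][2-hydroxy-4-methoxy-6-(3-methylbut-2-enyloxy)phenyl]methanone | O=C(c1c(O)cc(OC)cc1OCC=C(C)C)[C@@H]1O[C@H]1c1ccc(O)cc1 | intermediate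
9 | (2R,3R)-3-hydroxy-2-(4-hydroxyphenyl)-7-methoxy-5-(3-methylbut-2-enyloxy)-2,3-dihydro-4H-chromen-4-one | COc1cc(OCC=C(C)C)c2c(c1)O[C@H](c1ccc(O)cc1)[C@@H](O)C2=O | intermediate
10 | (2R,3R)-3-hydroxy-2-(4-hydroxyphenyl)-7-methoxy-6-(2-methylbut-3-en-2-yl)-2,3-dihydro-4H-chromene-4,5(6H)-dione (C6 epimers) | COC1=CC2=C(C(=O)C1C(C)(C)C=C)C(=O)[C@H](O)[C@@H](c1ccc(O)cc1)O2 | intermediate
11 | (2R,3R)-3-hydroxy-2-(4-hydroxyphenyl)-7-methoxy-8-(3-methylbut-2-enyl)-2,3-dihydro-4H-chromene-4,5(8H)-dione (C8 epimers) | COC1=CC(=O)C2=C(O[C@H](c3ccc(O)cc3)[C@@H](O)C2=O)C1CC=C(C)C | intermediate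
12 | (2R,3R)-3,5-dihydroxy-2-(4-hydroxyphenyl)-7-methoxy-8-(3-methylbut-2-enyl)-2,3-dihydro-4H-chromen-4-one | COc1cc(O)c2c(c1CC=C(C)C)O[C@H](c1ccc(O)cc1)[C@@H](O)C2=O | target

**Step count**

Total steps: 4. Longest linear sequence: 4 (1 → 3 → 5 → 9 → 12).

**Steps most likely to fail**

Step 3 (most at risk). The chloro ketone is flanked by two ortho oxygens and the aldehyde is electron-rich, so the enantiomeric excess and rate of the Darzens step are uncertain. Hydroxide may also strip or shift a silyl group, and a freed 2'-phenoxide would close to a benzofuranone. If only the sense of induction is wrong, the pseudo-enantiomeric N-(4-trifluoromethylbenzyl)cinchoninium bromide is used instead. The fallback changes the bond construction from a C–C-forming Darzens reaction to epoxidation of a preformed enone. It sets out from 3: Claisen–Schmidt condensation with 4-hydroxybenzaldehyde (KOH, EtOH) gives the chalcone (E)-1-[2-hydroxy-4-methoxy-6-(3-methylbut-2-enyloxy)phenyl]-3-(4-hydroxyphenyl)prop-2-en-1-one F1. Silylation of both phenols (iPr3SiOTf, 2,6-lutidine, CH2Cl2) gives the bis-silyl chalcone (E)-1-[4-methoxy-2-(3-methylbut-2-enyloxy)-6-(triisopropylsilyloxy)phenyl]-3-[4-(triisopropylsilyloxy)phenyl]prop-2-en-1-one F2. Juliá–Colonna epoxidation (poly-L-leucine, urea–H2O2, DBU, THF), which is nucleophilic and leaves the prenyl alkene alone, gives [(2R,3S)-3-[4-(triisopropylsilyloxy)phenyl]oxiran-2-yl][4-methoxy-2-(3-methylbut-2-enyloxy)-6-(triisopropylsilyloxy)phenyl]methanone F3. Bu4NF/AcOH in THF then takes F3 through 8, and the fallback comes back to the route at 9.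

Step 2. Electrophilic chlorine may also attack the electron-rich arene or the prenyl alkene, and the enol ether may hydrolyse before it is chlorinated. The fallback replaces electrophilic chlorination by a diazo ketone that takes up chloride as a nucleophile. It sets out from 3: silylation (iPr3SiOTf, 2,6-lutidine) gives 1-[4-methoxy-2-(3-methylbut-2-enyloxy)-6-(triisopropylsilyloxy)phenyl]ethanone F4. Trifluoroacetylation of its lithium enolate (LiN(SiMe3)2, CF3CO2CH2CF3, THF, −78 °C) gives 4,4,4-trifluoro-1-[4-methoxy-2-(3-methylbut-2-enyloxy)-6-(triisopropylsilyloxy)phenyl]butane-1,3-dione F5. Detrifluoroacetylative diazo transfer (MeSO2N3, Et3N, MeCN) gives 2-diazo-1-[4-methoxy-2-(3-methylbut-2-enyloxy)-6-(triisopropylsilyloxy)phenyl]ethanone F6. One equivalent of HCl in Et2O at −30 °C converts F6 with loss of nitrogen into the chloro ketone, so the fallback comes back at 5.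

Step 4. The rearrangement may stop at, or favour, the 6-(1,1-dimethylallyl) ortho product, and the free 3-OH/4'-OH flavanonol may suffer at 85 °C (C2 epimerisation through the quinone methide, oxidation). The fallback moves the sigmatropic transfer onto a protected substrate of the type for which the europium-catalysed para-selective transfer is documented. It sets out from 9: acetylation (Ac2O, pyridine, 0 °C) gives (2R,3R)-2-(4-acetoxyphenyl)-7-methoxy-5-(3-methylbut-2-enyloxy)-4-oxo-3,4-dihydro-2H-chromen-3-yl acetate F7. Heating F7 with Eu(fod)3 in chlorobenzene leads through the ortho-dienone (2R,3R)-2-(4-acetoxyphenyl)-7-methoxy-6-(2-methylbut-3-en-2-yl)-4,5-dioxo-3,4,5,6-tetrahydro-2H-chromen-3-yl acetate F8 and the para-dienone (2R,3R)-2-(4-acetoxyphenyl)-7-methoxy-8-(3-methylbut-2-enyl)-4,5-dioxo-3,4,5,8-tetrahydro-2H-chromen-3-yl acetate F9 to (2R,3R)-2-(4-acetoxyphenyl)-5-hydroxy-7-methoxy-8-(3-methylbut-2-enyl)-4-oxo-3,4-dihydro-2H-chromen-3-yl acetate F10. Brief methanolysis (K2CO3, MeOH, 0 °C) removes both acetates, and the fallback comes back at 12.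

**Further compounds**

F1 | step 3 | (E)-1-[2-hydroxy-4-methoxy-6-(3-methylbut-2-enyloxy)phenyl]-3-(4-hydroxyphenyl)prop-2-en-1-one | O=C(/C=C/c1ccc(O)cc1)c1c(O)cc(OC)cc1OCC=C(C)C
F2 | step 3 | (E)-1-[4-methoxy-2-(3-methylbut-2-enyloxy)-6-(triisopropylsilyloxy)phenyl]-3-[4-(triisopropylsilyloxy)phenyl]prop-2-en-1-one | O=C(/C=C/c1ccc(O[Si](C(C)C)(C(C)C)C(C)C)cc1)c1c(O[Si](C(C)C)(C(C)C)C(C)C)cc(OC)cc1OCC=C(C)C
F3 | step 3 | [(2R,3S)-3-[4-(triisopropylsilyloxy)phenyl]oxiran-2-yl][4-methoxy-2-(3-methylbut-2-enyloxy)-6-(triisopropylsilyloxy)phenyl]methanone | O=C(c1c(O[Si](C(C)C)(C(C)C)C(C)C)cc(OC)cc1OCC=C(C)C)[C@@H]1O[C@H]1c1ccc(O[Si](C(C)C)(C(C)C)C(C)C)cc1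
F4 | step 2 | 1-[4-methoxy-2-(3-methylbut-2-enyloxy)-6-(triisopropylsilyloxy)phenyl]ethanone | CC(=O)c1c(O[Si](C(C)C)(C(C)C)C(C)C)cc(OC)cc1OCC=C(C)C
F5 | step 2 | 4,4,4-trifluoro-1-[4-methoxy-2-(3-methylbut-2-enyloxy)-6-(triisopropylsilyloxy)phenyl]butane-1,3-dione | O=C(CC(=O)C(F)(F)F)c1c(O[Si](C(C)C)(C(C)C)C(C)C)cc(OC)cc1OCC=C(C)C
F6 | step 2 | 2-diazo-1-[4-methoxy-2-(3-methylbut-2-enyloxy)-6-(triisopropylsilyloxy)phenyl]ethanone | [N-]=[N+]=CC(=O)c1c(O[Si](C(C)C)(C(C)C)C(C)C)cc(OC)cc1OCC=C(C)C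
F7 | step 4 | (2R,3R)-2-(4-acetoxyphenyl)-7-methoxy-5-(3-methylbut-2-enyloxy)-4-oxo-3,4-dihydro-2H-chromen-3-yl acetate | COc1cc(OCC=C(C)C)c2c(c1)O[C@H](c1ccc(OC(C)=O)cc1)[C@@H](OC(C)=O)C2=O
F8 | step 4 | (2R,3R)-2-(4-acetoxyphenyl)-7-methoxy-6-(2-methylbut-3-en-2-yl)-4,5-dioxo-3,4,5,6-tetrahydro-2H-chromen-3-yl acetate (C6 epimers) | COC1=CC2=C(C(=O)C1C(C)(C)C=C)C(=O)[C@H](OC(C)=O)[C@@H](c1ccc(OC(C)=O)cc1)O2
F9 | step 4 | (2R,3R)-2-(4-acetoxyphenyl)-7-methoxy-8-(3-methylbut-2-enyl)-4,5-dioxo-3,4,5,8-tetrahydro-2H-chromen-3-yl acetate (C8 epimers) | COC1=CC(=O)C2=C(O[C@H](c3ccc(OC(C)=O)cc3)[C@@H](OC(C)=O)C2=O)C1CC=C(C)C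
F10 | step 4 | (2R,3R)-2-(4-acetoxyphenyl)-5-hydroxy-7-methoxy-8-(3-methylbut-2-enyl)-4-oxo-3,4-dihydro-2H-chromen-3-yl acetate | COc1cc(O)c2c(c1CC=C(C)C)O[C@H](c1ccc(OC(C)=O)cc1)[C@@H](OC(C)=O)C2=O
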